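The route rests on cutting ring C at O1–C2 and C3–C4, which leaves a ring A salicylaldehyde and a two-carbon aryl unit. Ring A is mirror-symmetric about the C4a–C7 axis, so the two phenolic oxygens flanking the carbonyl carbon are equivalent: either can direct a rhodium catalyst into the formyl C–H bond and either can become O1, the other ending as the chelated 5-OH. In one flask, this aldehyde is added across the terminal alkyne of 4-ethynylphenol (C3–C4), and the resulting 2',6'-dihydroxychalcone is closed by a chiral bifunctional thiourea (O1–C2), setting C2 as S. The precursor is simply a prenylated phloroglucinaldehyde methyl ether plus an arylacetylene.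

Key step: step 3

Assumption: the thiourea pseudoenantiomer is taken to be the one that directs the phenol oxygen to the Si face of C-β (giving 2S); the choice between the quinidine- and quinine-derived forms is fixed in a first run.

Step 1
Reactants: 1 2,4,6-trihydroxybenzaldehyde; 2 1-bromo-3-methylbut-2-ene (prenyl bromide, 2.2 equiv)
Product: 3 2,4,6-trihydroxy-3,5-bis(3-methylbut-2-en-1-yl)benzaldehyde
Conditions: 10% aq KOH, 0 °C to rt; then cold dilute HCl
Reagents that add atoms: none
Why: Double C-alkylation of the ambident phloroglucinol polyphenoxide at its two free ring carbons, favoured over O-alkylation in water and held at the diprenyl stage by stoichiometry and low temperature; no stereocentre is formed.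

Step 2
Reactants: 3 2,4,6-trihydroxy-3,5-bis(3-methylbut-2-en-1-yl)benzaldehyde
Product: 4 2,6-dihydroxy-4-methoxy-3,5-bis(3-methylbut-2-en-1-yl)benzaldehyde
Conditions: MeI (1.05 equiv), K2CO3 (1.1 equiv), acetone, 0 °C to rt
Reagents that add atoms: iodomethane, CI
Why: Williamson etherification of the most acidic hydroxyl, the one para to the formyl group, while the two ortho hydroxyls, hydrogen-bonded to the formyl oxygen, are less acidic and less nucleophilic; no stereocentre is formed.

Step 3
Reactants: 4 2,6-dihydroxy-4-methoxy-3,5-bis(3-methylbut-2-en-1-yl)benzaldehyde; 5 4-ethynylphenol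
Product: 7 (2S)-5-hydroxy-2-(4-hydroxyphenyl)-7-methoxy-6,8-bis(3-methylbut-2-en-1-yl)-2,3-dihydro-4H-chromen-4-one, via chalcone 6 (not isolated)
Conditions: [Rh(cod)(OMe)]2 (2.5 mol %), 1,1'-bis(diphenylphosphino)ferrocene (5.5 mol %), toluene, 60 °C, 5 added slowly; then −25 °C, the N-[3,5-bis(trifluoromethyl)phenyl]thiourea of 9-amino-9-deoxy-epi-quinidine or 9-amino-9-deoxy-epi-quinine (15 mol %, one pseudoenantiomer, selected for the 2S flavanone); AcOH quench
Reagents that add atoms: none
Why: The monovalent rhodium phenoxide chelate formed from 4 (either of its two equivalent ortho oxygens) inserts into the formyl C–H bond, the acyl rhodium hydride adds syn across the alkyne of 5 with hydride going to the internal and rhodium to the terminal carbon, and C–C reductive elimination gives the (E)-chalcone 6 (bond C3–C4); the chiral amine-thiourea added to the same flask then closes ring C (bond O1–C2). The closest known reaction type is the tandem rhodium-catalysed alkyne hydroacylation/oxa-Michael addition of salicylaldehydes to chroman-4-ones, combined with the known cinchona-thiourea-catalysed enantioselective cyclisation of 2'-hydroxychalcones. Ring C closes in the 6-endo-trig mode, a 2'-phenol oxygen adding to C-β of the enone while the 6'-OH stays hydrogen-bonded to the carbonyl and ends as the 5-OH. C2, the only new stereocentre, is under catalyst control: the quinuclidine nitrogen ion-pairs with the attacking phenol and the thiourea binds the carbonyl oxygen, so that the selected pseudoenantiomer delivers oxygen to the Si face of C-β, which is 2S. The step needs linear rather than branched hydroacylation, no reaction of the two prenyl groups and no ring closure before the chiral catalyst is present; the terminal aryl alkyne with a chelating diphosphine, the inertness of trisubstituted alkenes towards rhodium hydride insertion, and base-free non-polar conditions followed by low temperature secure these. No choice between the two ortho hydroxyls is needed, because the mirror symmetry of ring A makes both closures give the same product.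

Compound list
1 | 2,4,6-trihydroxybenzaldehyde | O=Cc1c(O)cc(O)cc1O | starting material
2 | 1-bromo-3-methylbut-2-ene (prenyl bromide) | CC(C)=CCBr | starting material
3 | 2,4,6-trihydroxy-3,5-bis(3-methylbut-2-en-1-yl)benzaldehyde | O=Cc1c(O)c(CC=C(C)C)c(O)c(CC=C(C)C)c1O | intermediate
4 | 2,6-dihydroxy-4-methoxy-3,5-bis(3-methylbut-2-en-1-yl)benzaldehyde | COc1c(CC=C(C)C)c(O)c(C=O)c(O)c1CC=C(C)C | intermediate
5 | 4-ethynylphenol | C#Cc1ccc(O)cc1 | starting material
6 | (E)-1-[2,6-dihydroxy-4-methoxy-3,5-bis(3-methylbut-2-en-1-yl)phenyl]-3-(4-hydroxyphenyl)prop-2-en-1-one (chalcone, not isolated) | COc1c(CC=C(C)C)c(O)c(C(=O)/C=C/c2ccc(O)cc2)c(O)c1CC=C(C)C | intermediate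
7 | (2S)-5-hydroxy-2-(4-hydroxyphenyl)-7-methoxy-6,8-bis(3-methylbut-2-en-1-yl)-2,3-dihydro-4H-chromen-4-one | COc1c(CC=C(C)C)c(O)c2c(c1CC=C(C)C)O[C@H](c1ccc(O)cc1)CC2=O | target

Total step count: 3
Longest linear sequence: 3 steps (1 to 3 to 4 to 7)

Steps most likely to fail

Step 3. The chalcone may close without the chiral catalyst during the warm rhodium stage, or the 5-hydroxyflavanone may reopen and reclose under the amine, so that enantiomeric purity is lost. Rhodium-induced oligomerisation of the terminal alkyne or branched insertion would also lower conversion. The fallback gives up asymmetric catalysis for resolution with recycling; it sets out from 4 and 5 and comes back at 7. The same rhodium-catalysed hydroacylation is run to completion and the ring closure is finished with an achiral base (catalytic DBU, rt), which should give racemic 5-hydroxy-2-(4-hydroxyphenyl)-7-methoxy-6,8-bis(3-methylbut-2-en-1-yl)-2,3-dihydro-4H-chromen-4-one F1. The enantiomers are then separated by preparative chromatography on an amylose tris(3,5-dimethylphenylcarbamate) stationary phase, which should give 7 and its (2R)-enantiomer F2. F2 is returned to F1 by base-catalysed ring opening and reclosure through chalcone 6 (catalytic DBU) and resolved again, so that the material is not lost.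

Step 1. Geminal over-alkylation to dearomatised cyclohexadienones, O-alkylation and incomplete alkylation may compete, leaving the 3,5-diprenyl compound as a minor part of a mixture that is hard to separate. The fallback brings in the side chains by sigmatropic rearrangement and olefin metathesis; it sets out from 1 and comes back at 4, so that step 2 is also bypassed.
- Compound 1 is first methylated at its unhindered para hydroxyl (MeI 1.0 equiv, K2CO3, acetone) to 2,6-dihydroxy-4-methoxybenzaldehyde F3.
- Bis-O-allylation (allyl bromide, K2CO3, DMF, 60 °C) should give 2,6-bis(allyloxy)-4-methoxybenzaldehyde F4.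
- A double aromatic Claisen rearrangement (N,N-diethylaniline, 190 °C) should move each allyl group to the only free ortho carbon and give 3,5-diallyl-2,6-dihydroxy-4-methoxybenzaldehyde F5.
- Cross-metathesis with 2-methylbut-2-ene (second-generation Grubbs catalyst, RuCl2(=CHPh)(PCy3)(H2IMes), CH2Cl2, 40 °C) should turn both allyl groups into prenyl groups and give 4.

Step 2. Alkylation of a second oxygen, or dearomatising C-methylation of the electron-rich ring, may accompany the wanted etherification of the hindered 4-hydroxyl. The fallback replaces phenoxide alkylation by a Mitsunobu etherification; it sets out from 3 and comes back at 4. The methyl group is taken from methanol (MeOH, PPh3, DIAD, THF, 0 °C). No phenoxide is generated in bulk, the alkoxyphosphonium electrophile should be taken only by the most acidic, non-chelated hydroxyl, and C-alkylation is not expected for this reaction type. No new compound is formed on the way.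

Further compounds
F1 | step 3 | racemic 5-hydroxy-2-(4-hydroxyphenyl)-7-methoxy-6,8-bis(3-methylbut-2-en-1-yl)-2,3-dihydro-4H-chromen-4-one | COc1c(CC=C(C)C)c(O)c2c(c1CC=C(C)C)OC(c1ccc(O)cc1)CC2=O
F2 | step 3 | (2R)-5-hydroxy-2-(4-hydroxyphenyl)-7-methoxy-6,8-bis(3-methylbut-2-en-1-yl)-2,3-dihydro-4H-chromen-4-one | COc1c(CC=C(C)C)c(O)c2c(c1CC=C(C)C)O[C@@H](c1ccc(O)cc1)CC2=O
F3 | step 1 | 2,6-dihydroxy-4-methoxybenzaldehyde | COc1cc(O)c(C=O)c(O)c1
F4 | step 1 | 2,6-bis(allyloxy)-4-methoxybenzaldehyde | COc1cc(OCC=C)c(C=O)c(OCC=C)c1
F5 | step 1 | 3,5-diallyl-2,6-dihydroxy-4-methoxybenzaldehyde | COc1c(CC=C)c(O)c(C=O)c(O)c1CC=C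
F0 | step 2 | none | none
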